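Numbering for the spiro compounds: ring A = C1 (carries the exocyclic CH2), C2, C3, C4 (Br), C5 (CMe2), C6 (spiro atom); ring B = C6, C7, C8, C9 (Me, Cl), C10 (Br), C11.
Feature: a 1,1-disubstituted methylene on C1 sits directly beside the quaternary spiro atom C6, and C9 of ring B carries a heteroatom. This is the retron of an oxy-Cope shift in which a vinyl terminus (C7) bonds to C6 of a ring-fusion C1=C6 alkene while the C9–CH2 ring bond breaks, so ring B as a C9 ketone goes back to a fused 2-vinyl-octalin-2-ol.
Late disconnections: C10–Br (SN2 on C10–O); C9–Cl (chloride opening of an acetoxonium ion from a cis-diol); C4–Br (Appel inversion of a carbinol set by CBS reduction); C9–CH3 (cross-coupling of an enol triflate made with a chiral lithium amide, the event that makes C6 stereogenic).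
Ring order: ring A and an anisole ring come with 6-methoxy-2-tetralone. Birch reduction turns the arene into the cyclohexenone ring that is later opened. Ring B is closed last, in the [3,3] step.

Key step: step 7

Assumption: the sense of enolisation by lithium (S,S)-bis(1-phenylethyl)amide is carried over from 4-substituted cyclohexanones, with equatorial C5 taking the place of the 4-substituent. If the spiro ketone responds in the opposite sense, the equally available (R,R)-amine is used.

Step 1
Reactants: 1 6-methoxy-2-tetralone; 2 methyl iodide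
Product: 3 6-methoxy-1,1-dimethyl-3,4-dihydronaphthalen-2(1H)-one
Conditions: KOt-Bu (2.3 equiv), MeI (2.6 equiv), THF/t-BuOH, 0 °C → rt
Reagents that add atoms: methyl iodide, CI
Why: Exhaustive enolate C-alkylation; the benzylic C1–H of a 2-tetralone is the most acidic site, so both methyl groups should enter there, and the quaternary carbon so formed stops further alkylation at that position.

Step 2
Reactants: 3 6-methoxy-1,1-dimethyl-3,4-dihydronaphthalen-2(1H)-one
Product: 4 (2S)-6-methoxy-1,1-dimethyl-1,2,3,4-tetrahydronaphthalen-2-ol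
Conditions: (R)-2-methyl-CBS-oxazaborolidine (10 mol%), BH3·SMe2, THF, −20 °C; MeOH
Reagents that add atoms: none
Why: Corey–Bakshi–Shibata reduction; the carbonyl lies between a quaternary benzylic carbon and a CH2 group, so the (R)-oxazaborolidine should deliver hydride to one face and set the (S)-carbinol that becomes C4.

Step 3
Reactants: 4 (2S)-6-methoxy-1,1-dimethyl-1,2,3,4-tetrahydronaphthalen-2-ol
Product: 5 (2S)-2-(tert-butyldimethylsilyloxy)-6-methoxy-1,1-dimethyl-1,2,3,4-tetrahydronaphthalene
Conditions: TBSOTf, 2,6-lutidine, CH2Cl2, 0 °C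
Reagents that add atoms: tert-butyldimethylsilyl triflate, CC(C)(C)[Si](C)(C)OS(=O)(=O)C(F)(F)F
Why: Silylation of a hindered secondary alcohol with the silyl triflate; the alkyl silyl ether withstands dissolving metal, oxalic acid, the organocerium reagent and KH, and keeps a second alkoxide out of the key step.

Step 4
Reactants: 5 (2S)-2-(tert-butyldimethylsilyloxy)-6-methoxy-1,1-dimethyl-1,2,3,4-tetrahydronaphthalene
Product: 6 (2S)-2-(tert-butyldimethylsilyloxy)-6-methoxy-1,1-dimethyl-1,2,3,4,5,8-hexahydronaphthalene
Conditions: Li, t-BuOH, NH3(l)/THF, −78 → −33 °C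
Reagents that add atoms: none
Why: Birch reduction of an anisole; protonation ortho and meta to OMe leaves the enol ether and the tetrasubstituted ring-fusion alkene as a 1,4-diene, and the silyl ether and C4 are not touched.

Step 5
Reactants: 6 (2S)-2-(tert-butyldimethylsilyloxy)-6-methoxy-1,1-dimethyl-1,2,3,4,5,8-hexahydronaphthalene
Product: 7 (6S)-6-(tert-butyldimethylsilyloxy)-5,5-dimethyl-3,4,5,6,7,8-hexahydronaphthalen-2(1H)-one
Conditions: (CO2H)2, THF/MeOH/H2O, rt
Reagents that add atoms: water, O
Why: Mild enol ether hydrolysis as used for 19-nor-steroid 5(10)-en-3-ones; oxalic acid cleaves the enol ether but is too weak to move the tetrasubstituted alkene into conjugation or to remove the silyl ether.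

Step 6
Reactants: 7 (6S)-6-(tert-butyldimethylsilyloxy)-5,5-dimethyl-3,4,5,6,7,8-hexahydronaphthalen-2(1H)-one; 8 vinylmagnesium bromide
Product: 9 (6S)-6-(tert-butyldimethylsilyloxy)-5,5-dimethyl-2-vinyl-1,2,3,4,5,6,7,8-octahydronaphthalen-2-ol (both C2 epimers)
Conditions: CeCl3 (anhydrous), 8, THF, −78 °C; H2O work-up
Reagents that add atoms: vinylmagnesium bromide, C=C[Mg]Br
Why: Organocerium 1,2-addition; the weakly basic vinylcerium reagent should add to the easily enolised β,γ-unsaturated ketone without deprotonation or alkene migration, and the epimer mixture at the new carbinol is harmless because this centre is destroyed in step 7.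

Step 7
Reactants: 9 (6S)-6-(tert-butyldimethylsilyloxy)-5,5-dimethyl-2-vinyl-1,2,3,4,5,6,7,8-octahydronaphthalen-2-ol
Product: 12 (4S)-4-(tert-butyldimethylsilyloxy)-5,5-dimethyl-1-methylidenespiro[5.5]undecan-9-one, via potassium alkoxide 10 (not isolated), via potassium enolate 11 (not isolated)
Conditions: KH, 18-crown-6, THF, 0 → 66 °C; AcOH, −78 °C
Reagents that add atoms: none
Why: Proposed new method: KH with 18-crown-6 gives the dissociated alkoxide 10, whose charge weakens the allylic C9–CH2 ring bond; when the cyclohexene ring is a boat and the vinyl group stands in the flagpole position, the vinyl terminus C7 lies over C6, and a boat [3,3] shift (at its stepwise limit, heterolysis to a tethered allyl anion and vinyl ketone, then Michael addition through the substituted allyl terminus) forms C6–C7, cuts C9–CH2 and delivers enolate 11 and the C1 methylene in one event. The closest known reactions are anionic oxy-Cope rearrangements through boat transition states in bicyclic carbinols, the [3,3] and [1,3] rearrangements of medium-ring 1-vinylcycloalk-3-enols, and the degenerate Cope rearrangement of 4-vinylcyclohexene, none of which shows this shift on a 1-vinylcyclohex-3-enol with a tetrasubstituted ring-fusion alkene. Ring B closes across the 1,4-positions of the old ring as a six-membered ring (6-endo-trig in the Michael picture) while the old cyclohexene ring opens. No lasting stereocentre arises: C6 is stereogenic only in enolate 11 and becomes a non-stereogenic spiro atom once protonation gives the symmetric ring B of 12, C4 is a spectator, and so both carbinol epimers of 9 converge. The step needs periselectivity for [3,3] over the [1,3] shift to the ring-expanded cyclooct-4-enone and over fragmentation without reclosure; six- against eight-membered closure and the alkoxide-to-enolate energy gain speak for it, crowding at C6 beside C5 and poor overlap of the breaking ring bond with the alkene speak against it, so it is not assured. The silyl ether keeps the C4 oxygen from becoming a second alkoxide that could trigger retro-allylation at the homoallylic C4–C5 bond.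

Step 8
Reactants: 12 (4S)-4-(tert-butyldimethylsilyloxy)-5,5-dimethyl-1-methylidenespiro[5.5]undecan-9-one
Product: 14 (4S,6R)-4-(tert-butyldimethylsilyloxy)-5,5-dimethyl-1-methylidenespiro[5.5]undec-9-en-9-yl triflate, via lithium enolate 13 (not isolated)
Conditions: (S,S)-bis(1-phenylethyl)amine·HCl, n-BuLi (2 equiv), THF, −78 °C; 12; Comins' reagent, −78 → 0 °C
Reagents that add atoms: N-(5-chloropyridin-2-yl)bis(trifluoromethanesulfonimide) (Comins' reagent), O=S(=O)(N(c1ccc(Cl)cn1)S(=O)(=O)C(F)(F)F)C(F)(F)F
Why: Group-selective deprotonation with a C2-symmetric chiral lithium amide in the presence of LiCl, then O-triflation; ring B sits in the chair with sp2 C1 axial and bulky C5 equatorial, the amide chooses between the two axial α-hydrogens on C8 and C10, and removal of the C10 hydrogen makes C6 stereogenic with the (R) configuration under reagent control.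

Step 9
Reactants: 14 (4S,6R)-4-(tert-butyldimethylsilyloxy)-5,5-dimethyl-1-methylidenespiro[5.5]undec-9-en-9-yl triflate; 15 methylmagnesium bromide
Product: 16 (4S,6R)-4-(tert-butyldimethylsilyloxy)-5,5,9-trimethyl-1-methylidenespiro[5.5]undec-9-ene
Conditions: 15, Fe(acac)3 (5 mol%), THF/NMP, −30 → 0 °C
Reagents that add atoms: methylmagnesium bromide, C[Mg]Br
Why: Iron-catalysed Kumada-type cross-coupling of an alkenyl triflate, which is fast at low temperature, keeps the alkene position (and with it the C6 configuration) and leaves the silyl ether and the hindered methylene alone.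

Step 10
Reactants: 16 (4S,6R)-4-(tert-butyldimethylsilyloxy)-5,5,9-trimethyl-1-methylidenespiro[5.5]undec-9-ene
Product: 17 (4S,6R)-5,5,9-trimethyl-1-methylidenespiro[5.5]undec-9-en-4-ol
Conditions: n-Bu4NF, THF, 60 °C
Reagents that add atoms: none
Why: Fluoride cleavage of the silyl ether, with warming because the ether is neopentylic; neither alkene nor any stereocentre is affected.

Step 11
Reactants: 17 (4S,6R)-5,5,9-trimethyl-1-methylidenespiro[5.5]undec-9-en-4-ol
Product: 18 (4R,6R)-4-bromo-5,5,9-trimethyl-1-methylidenespiro[5.5]undec-9-ene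
Conditions: CBr4, P(n-Oct)3, 2,6-lutidine, toluene, 70 °C
Reagents that add atoms: carbon tetrabromide, BrC(Br)(Br)Br
Why: Appel bromination as applied to hindered secondary alcohols and to the 2,2-dimethylcyclohexanols of brominated terpenoids; bromide displaces the oxyphosphonium group from the backside, so the (4S)-alcohol should give the (4R)-bromide (equatorial on ring A), and a stereospecific SN2 process is required because a planar C4 intermediate would lose its relation to C6.

Step 12
Reactants: 18 (4R,6R)-4-bromo-5,5,9-trimethyl-1-methylidenespiro[5.5]undec-9-ene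
Product: 19 (4R,6R,9S,10R)-4-bromo-5,5,9-trimethyl-1-methylidenespiro[5.5]undecane-9,10-diol
Conditions: OsO4 (3 mol%), NMO, acetone/H2O, 0 °C → rt
Reagents that add atoms: N-methylmorpholine N-oxide, C[N+]1([O-])CCOCC1; water, O; OsO4 as oxygen carrier, O=[Os](=O)(=O)=O
Why: Upjohn syn-dihydroxylation; the trisubstituted C9=C10 alkene should react before the C1 methylene (screened on one face by the axial ring B methylene on C6 and on the other by the axial C5 methyl), and OsO4 approaches ring B anti to pseudo-axial C1, as 2-ene steroids are attacked anti to the angular methyl, placing both oxygens on the C5 side.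

Step 13
Reactants: 19 (4R,6R,9S,10R)-4-bromo-5,5,9-trimethyl-1-methylidenespiro[5.5]undecane-9,10-diol
Product: 22 (4R,6R,9R,10R)-4-bromo-9-chloro-5,5,9-trimethyl-1-methylidenespiro[5.5]undecan-10-yl acetate, via cyclic orthoacetate 20 (not isolated), via acetoxonium chloride 21 (not isolated)
Conditions: MeC(OMe)3, PPTS (cat.), CH2Cl2, rt; then TMSCl, CH2Cl2, 0 °C → rt
Reagents that add atoms: trimethyl orthoacetate, COC(C)(OC)OC; chlorotrimethylsilane, C[Si](C)(C)Cl
Why: Mattocks–Moffatt-type conversion of a cis-diol into a trans-chlorohydrin ester; chloride should open 21 with inversion at C9, where the C–O bond is tertiary and axial with an open backside, and not at C10, whose backside is covered by axial C1, whereas an epoxide on the same face was avoided because attack at C9 would run against the Fürst–Plattner rule.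

Step 14
Reactants: 22 (4R,6R,9R,10R)-4-bromo-9-chloro-5,5,9-trimethyl-1-methylidenespiro[5.5]undecan-10-yl acetate
Product: 23 (4R,6R,9R,10R)-4-bromo-9-chloro-5,5,9-trimethyl-1-methylidenespiro[5.5]undecan-10-ol
Conditions: i-Bu2AlH, CH2Cl2, −78 °C; aqueous work-up
Reagents that add atoms: none
Why: Reductive removal of the acetate at low temperature avoids a basic alkoxide that could close to an epoxide or eliminate HCl, and the C–Cl bond, the C–Br bond and the methylene are inert under these conditions.

Step 15
Reactants: 23 (4R,6R,9R,10R)-4-bromo-9-chloro-5,5,9-trimethyl-1-methylidenespiro[5.5]undecan-10-ol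
Product: 25 (4R,6R,9R,10S)-4,10-dibromo-9-chloro-5,5,9-trimethyl-1-methylidenespiro[5.5]undecane, via C10 triflate 24 (not isolated)
Conditions: Tf2O, pyridine, CH2Cl2, −40 → 0 °C; then n-Bu4NBr (1.2 equiv), toluene, 0 → 40 °C
Reagents that add atoms: tetrabutylammonium bromide, CCCC[N+](CCCC)(CCCC)CCCC.[Br-]; triflic anhydride (atoms kept only in 24), O=S(=O)(OS(=O)(=O)C(F)(F)F)C(F)(F)F
Why: Sulfonate displacement (SN2) with inversion; in the preferred chair the C10 triflate is equatorial, so no C–H or C–Cl bond is antiperiplanar to it (E2 and chlorine participation are switched off) and the β-chlorine retards ionisation, leaving backside attack by soluble bromide from the C1 face, which turns (10R)-O into (10S)-Br cis to chlorine.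

Compound list
1 | 6-methoxy-3,4-dihydronaphthalen-2(1H)-one (6-methoxy-2-tetralone) | COc1ccc2c(c1)CCC(=O)C2 | starting material
2 | methyl iodide | CI | starting material
3 | 6-methoxy-1,1-dimethyl-3,4-dihydronaphthalen-2(1H)-one | COc1ccc2c(c1)CCC(=O)C2(C)C | intermediate
4 | (2S)-6-methoxy-1,1-dimethyl-1,2,3,4-tetrahydronaphthalen-2-ol | COc1ccc2c(c1)CC[C@H](O)C2(C)C | intermediate
5 | (2S)-2-(tert-butyldimethylsilyloxy)-6-methoxy-1,1-dimethyl-1,2,3,4-tetrahydronaphthalene | COc1ccc2c(c1)CC[C@H](O[Si](C)(C)C(C)(C)C)C2(C)C | intermediate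
6 | (2S)-2-(tert-butyldimethylsilyloxy)-6-methoxy-1,1-dimethyl-1,2,3,4,5,8-hexahydronaphthalene | COC1=CCC2=C(C1)CC[C@H](O[Si](C)(C)C(C)(C)C)C2(C)C | intermediate
7 | (6S)-6-(tert-butyldimethylsilyloxy)-5,5-dimethyl-3,4,5,6,7,8-hexahydronaphthalen-2(1H)-one | O=C1CCC2=C(C1)CC[C@H](O[Si](C)(C)C(C)(C)C)C2(C)C | intermediate
8 | vinylmagnesium bromide | C=C[Mg]Br | starting material
9 | (6S)-6-(tert-butyldimethylsilyloxy)-5,5-dimethyl-2-vinyl-1,2,3,4,5,6,7,8-octahydronaphthalen-2-ol, both C2 epimers | C=CC1(O)CCC2=C(C1)CC[C@H](O[Si](C)(C)C(C)(C)C)C2(C)C | intermediate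
10 | potassium alkoxide of 9 | [K+].C=CC1([O-])CCC2=C(C1)CC[C@H](O[Si](C)(C)C(C)(C)C)C2(C)C | intermediate
11 | potassium enolate of 12 (C6 configuration unassigned) | [K+].C=C1CC[C@H](O[Si](C)(C)C(C)(C)C)C(C)(C)C12CCC([O-])=CC2 | intermediate
12 | (4S)-4-(tert-butyldimethylsilyloxy)-5,5-dimethyl-1-methylidenespiro[5.5]undecan-9-one | C=C1CC[C@H](O[Si](C)(C)C(C)(C)C)C(C)(C)C12CCC(=O)CC2 | intermediate
13 | lithium (4S,6R)-4-(tert-butyldimethylsilyloxy)-5,5-dimethyl-1-methylidenespiro[5.5]undec-9-en-9-olate | [Li+].C=C1CC[C@H](O[Si](C)(C)C(C)(C)C)C(C)(C)[C@@]12CCC([O-])=CC2 | intermediate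
14 | (4S,6R)-4-(tert-butyldimethylsilyloxy)-5,5-dimethyl-1-methylidenespiro[5.5]undec-9-en-9-yl triflate | C=C1CC[C@H](O[Si](C)(C)C(C)(C)C)C(C)(C)[C@@]12CCC(OS(=O)(=O)C(F)(F)F)=CC2 | intermediate
15 | methylmagnesium bromide | C[Mg]Br | starting material
16 | (4S,6R)-4-(tert-butyldimethylsilyloxy)-5,5,9-trimethyl-1-methylidenespiro[5.5]undec-9-ene | C=C1CC[C@H](O[Si](C)(C)C(C)(C)C)C(C)(C)[C@@]12CCC(C)=CC2 | intermediate
17 | (4S,6R)-5,5,9-trimethyl-1-methylidenespiro[5.5]undec-9-en-4-ol | C=C1CC[C@H](O)C(C)(C)[C@@]12CCC(C)=CC2 | intermediate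
18 | (4R,6R)-4-bromo-5,5,9-trimethyl-1-methylidenespiro[5.5]undec-9-ene | C=C1CC[C@@H](Br)C(C)(C)[C@@]12CCC(C)=CC2 | intermediate
19 | (4R,6R,9S,10R)-4-bromo-5,5,9-trimethyl-1-methylidenespiro[5.5]undecane-9,10-diol | C=C1CC[C@@H](Br)C(C)(C)[C@@]12CC[C@](C)(O)[C@H](O)C2 | intermediate
20 | cyclic methyl orthoacetate of 19 (orthoester carbon unassigned) | C=C1CC[C@@H](Br)C(C)(C)[C@@]12CC[C@]3(C)OC(C)(OC)O[C@@H]3C2 | intermediate
21 | 2-methyl-1,3-dioxolan-2-ylium chloride fused at C9–C10 on the C5 face | C=C1CC[C@@H](Br)C(C)(C)[C@@]12CC[C@]3(C)OC(C)=[O+][C@@H]3C2.[Cl-] | intermediate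
22 | (4R,6R,9R,10R)-4-bromo-9-chloro-5,5,9-trimethyl-1-methylidenespiro[5.5]undecan-10-yl acetate | C=C1CC[C@@H](Br)C(C)(C)[C@@]12CC[C@@](C)(Cl)[C@H](OC(C)=O)C2 | intermediate
23 | (4R,6R,9R,10R)-4-bromo-9-chloro-5,5,9-trimethyl-1-methylidenespiro[5.5]undecan-10-ol | C=C1CC[C@@H](Br)C(C)(C)[C@@]12CC[C@@](C)(Cl)[C@H](O)C2 | intermediate
24 | (4R,6R,9R,10R)-4-bromo-9-chloro-5,5,9-trimethyl-1-methylidenespiro[5.5]undecan-10-yl triflate | C=C1CC[C@@H](Br)C(C)(C)[C@@]12CC[C@@](C)(Cl)[C@H](OS(=O)(=O)C(F)(F)F)C2 | intermediate
25 | (4R,6R,9R,10S)-4,10-dibromo-9-chloro-5,5,9-trimethyl-1-methylidenespiro[5.5]undecane (CNP0211773.4) | C=C1CC[C@@H](Br)C(C)(C)[C@@]12CC[C@@](C)(Cl)[C@@H](Br)C2 | target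

Total step count: 15. Longest linear sequence: 15 (the route is fully linear).

Steps most likely to fail

1. Step 7 (proposed new method).
- What may go wrong: bonding at the unhindered CH2 terminus ([1,3] shift with ring expansion), heterolysis followed by proton transfer instead of reclosure, or no reaction because the breaking ring bond lies close to the nodal plane of the alkene.
- Fallback with known chemistry, from 7 back to 12: the same two bond changes are made one after the other, with silicon in the role of the negative charge.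
- Ketone 7 is deprotonated at the doubly activated CH2 between carbonyl and alkene [KN(SiMe3)2, THF, −78 °C] and oxidised with 2-(phenylsulfonyl)-3-phenyloxaziridine (Davis reagent) to the α-hydroxy ketone F1.
- Pb(OAc)4 in MeOH/benzene cleaves the ketol bond (the C9–CH2 bond) to the enal methyl ester F2.
- Luche reduction (NaBH4, CeCl3·7H2O, MeOH) gives the allylic alcohol F3.
- Palladium-catalysed allylic silylation [Me3SiSiMe3, Pd(BF4)2(MeCN)4, DMSO/MeOH] gives the primary allylsilane F4.
- MeNH(OMe)·HCl with i-PrMgCl gives the Weinreb amide F5, and 8 converts it into the vinyl ketone F6.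
- An intramolecular Hosomi–Sakurai reaction (EtAlCl2, CH2Cl2, −78 °C) joins the γ-carbon of the allylsilane (C6) to the enone terminus (C7) in a six-membered closure. It expels the silyl group, sets up the C1 methylene and, after protonation, gives 12.

2. Step 15.
- What may go wrong: slow backside approach of bromide along the face that carries axial C1 and next to fully substituted C9; ionisation of the triflate with ring contraction or chlorine migration; bromide exchange that epimerises the axial C10 bromide to its equatorial epimer.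
- Fallback, from 18 directly to 25 (replacing steps 12 to 15): oxygen is left out and selenium serves as both the electrophile and the later nucleofuge.
- PhSeCl adds anti across C9=C10 (MeCN, rt, thermodynamic control; seleniranium ion anti to C1, chloride at tertiary C9) to give the β-chloro selenide F7.
- One equivalent of Br2 (CH2Cl2, −78 °C → rt) is taken up by selenium faster than by the screened methylene and gives the selenide dibromide F8.
- The tetravalent selenium group of F8 is a much better leaving group than a sulfonate. It is displaced by its own bromide with inversion, as in the selenium-based syn-dichlorination of alkenes, to give 25.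

3. Step 11.
- What may go wrong: methyl migration from C5, ring contraction, or elimination toward C3 in place of substitution at the neopentyl carbon; acid-induced drift of the methylene into ring A.
- Fallback, from 12 back to 18: the displacement is moved to the stage right after the key step, and the activation is changed from an oxyphosphonium ion formed in situ to an isolated sulfonate.
- n-Bu4NF frees the hydroxy ketone F9, Tf2O/pyridine (CH2Cl2, −20 °C) gives the triflate F10, and LiBr in acetone displaces it with inversion to the bromo ketone F11.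
- At this stage no acid-labile trisubstituted alkene is present, and C4 is the only stereocentre.
- With bromine equatorial, ring A is locked so that the C1 methylene leans over C7/C8. The axial hydrogen on C10 is then the more exposed one, so the substrate should reinforce the chiral amide.
- The conditions of step 8 then give the bromo enol triflate F12.
- Negishi methylation (Me2Zn, Pd(PPh3)4, THF), which leaves a secondary alkyl bromide untouched, gives 18.

Further compounds
F1 | step 7 | (6S)-6-(tert-butyldimethylsilyloxy)-1-hydroxy-5,5-dimethyl-3,4,5,6,7,8-hexahydronaphthalen-2(1H)-one (C1 epimers) | O=C1CCC2=C(C1O)CC[C@H](O[Si](C)(C)C(C)(C)C)C2(C)C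
F2 | step 7 | methyl 3-[(5S)-5-(tert-butyldimethylsilyloxy)-2-formyl-6,6-dimethylcyclohex-1-en-1-yl]propanoate | COC(=O)CCC1=C(C=O)CC[C@H](O[Si](C)(C)C(C)(C)C)C1(C)C
F3 | step 7 | methyl 3-[(5S)-5-(tert-butyldimethylsilyloxy)-2-(hydroxymethyl)-6,6-dimethylcyclohex-1-en-1-yl]propanoate | COC(=O)CCC1=C(CO)CC[C@H](O[Si](C)(C)C(C)(C)C)C1(C)C
F4 | step 7 | methyl 3-{(5S)-5-(tert-butyldimethylsilyloxy)-6,6-dimethyl-2-[(trimethylsilyl)methyl]cyclohex-1-en-1-yl}propanoate | COC(=O)CCC1=C(C[Si](C)(C)C)CC[C@H](O[Si](C)(C)C(C)(C)C)C1(C)C
F5 | step 7 | 3-{(5S)-5-(tert-butyldimethylsilyloxy)-6,6-dimethyl-2-[(trimethylsilyl)methyl]cyclohex-1-en-1-yl}-N-methoxy-N-methylpropanamide | CON(C)C(=O)CCC1=C(C[Si](C)(C)C)CC[C@H](O[Si](C)(C)C(C)(C)C)C1(C)C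
F6 | step 7 | 5-{(5S)-5-(tert-butyldimethylsilyloxy)-6,6-dimethyl-2-[(trimethylsilyl)methyl]cyclohex-1-en-1-yl}pent-1-en-3-one | C=CC(=O)CCC1=C(C[Si](C)(C)C)CC[C@H](O[Si](C)(C)C(C)(C)C)C1(C)C
F7 | step 15 | (4R,6R,9R,10R)-4-bromo-9-chloro-5,5,9-trimethyl-1-methylidene-10-(phenylselanyl)spiro[5.5]undecane | C=C1CC[C@@H](Br)C(C)(C)[C@@]12CC[C@@](C)(Cl)[C@H]([Se]c3ccccc3)C2
F8 | step 15 | Se,Se-dibromide of F7 | C=C1CC[C@@H](Br)C(C)(C)[C@@]12CC[C@@](C)(Cl)[C@H]([Se](Br)(Br)c3ccccc3)C2
F9 | step 11 | (4S)-4-hydroxy-5,5-dimethyl-1-methylidenespiro[5.5]undecan-9-one | C=C1CC[C@H](O)C(C)(C)C12CCC(=O)CC2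
F10 | step 11 | (4S)-5,5-dimethyl-1-methylidene-9-oxospiro[5.5]undecan-4-yl triflate | C=C1CC[C@H](OS(=O)(=O)C(F)(F)F)C(C)(C)C12CCC(=O)CC2
F11 | step 11 | (4R)-4-bromo-5,5-dimethyl-1-methylidenespiro[5.5]undecan-9-one | C=C1CC[C@@H](Br)C(C)(C)C12CCC(=O)CC2
F12 | step 11 | (4R,6R)-4-bromo-5,5-dimethyl-1-methylidenespiro[5.5]undec-9-en-9-yl triflate | C=C1CC[C@@H](Br)C(C)(C)[C@@]12CCC(OS(=O)(=O)C(F)(F)F)=CC2
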